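(The earlier runs and the new flask were computed for substances that don't exist.)

1. I started from what was left of the target late in the violet run: [target] fell from 25.2% at 3.00 min to 4.7% at 8.00 min. I read from this a tail rate of 0.336 min⁻¹, the fall of ln[target] per minute late in a run, which I treated as a first-order decay constant, though it was read from scattered readings.

| flask | substrate | remark | time |
|---|---|---|---|
| violet | 1 mM | run made earlier |  |
| blue | 1.5 mM | run made earlier |  |
| flask | 2.0 mM |  | 10 min |

| run | time / min | target / % |
|---|---|---|
| violet | 0.417 | 13.5 |
| violet | 0.667 | 19.3 |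
| violet | 1.00 | 25.7 |
| violet | 2.00 | 28.1 |
| violet | 3.00 | 25.2 |
| violet | 5.00 | 12.6 |
| violet | 8.00 | 4.7 |
| blue | 0.417 | 14.3 |
| blue | 0.667 | 19.7 |
| blue | 1.00 | 25.3 |
| blue | 2.00 | 29.6 |
| blue | 3.00 | 25.3 |
| blue | 5.00 | 13.0 |
| blue | 8.00 | 4.5 |

(scatter of a reading: 1 percentage point)

- the best time, 10 min at the latest, for target
- the amount of target, in percent of the substrate charged, at that time



2. I took the peak as the crossing where making of target fell to the tail rate times [target].

3. I turned the question round. If the tail sped up with the charge, the blue tail had to be 1.50 times the violet one. The blue readings gave 0.345 min⁻¹, just 1.03 times the violet, which is less than that. So I expected the same curve at 2.0 mM, with a peak near 2.00 min and about 28.9%, the mean of the two readings there.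

4. The forecast gave 1.9 min and 29.5%, on the ground that “the kinetics look first-order”.

5. The flask gave 1.71 min and 28.1%, so the forecast stood.

    substrate + intermediate B → side product B (k = 13.0 L mol⁻¹ s⁻¹)
    substrate → side product A (k = 0.0200 s⁻¹)
    substrate ⇌ dormant form (K = 1.00, k = 0.0610 s⁻¹)
    substrate ⇌ intermediate A (K = 0.380, k = 0.690 s⁻¹)
    target → over-reaction product (k = 0.00590 s⁻¹)
    intermediate B → target (k = 0.0800 s⁻¹)
    substrate → intermediate B (k = 0.0240 s⁻¹)

6. In the flask, from 13.2% at 5.00 min, the tail rate gave 2.46% at 10.0 min, and the flask held 2.37%. The fall from best to end in the flask was worth 7.36 min at the tail rate. The neighbour at 8.0 mM went from a best of 22.7% to 1.96%, a fall worth 7.29 min at the tail rate. Its best lay lower than the forecast's 29.5%, so at that charge the forecast's number did not hold. It ended with more side product B than the flask, each unit counted as two: 17.3% against 5.53%.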